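**Assumption:** CIP analysis of the target SMILES gives (2S)-5,7,3',5'-tetrahydroxy-6,8-bis(3-methylbut-2-enyl)flavanone (6,8-diprenyl-5,7,3',5'-tetrahydroxyflavanone). C2 is its only stereocenter.

## Retrosynthetic overview
1. The target comes from removal of the two B-ring MOM ethers of the (2S)-bis-MOM flavanone.
2. That flavanone comes from an enantioselective intramolecular oxa-Michael closure of the C-ring. This is the last ring formed and it sets C2. The precursor is the 2'-hydroxychalcone.
3. The chalcone comes from Claisen–Schmidt condensation of 3,5-diprenylphloroacetophenone with 3,5-bis(MOM-oxy)benzaldehyde.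
4. The diprenyl ketone comes from C-diprenylation of commercial phloroacetophenone. The aldehyde comes from MOM protection of 3,5-dihydroxybenzaldehyde.

## Route

**Step 1**
Reactants: **1** 3,5-dihydroxybenzaldehyde; **2** chloromethyl methyl ether (MOMCl)
Product: **3** 3,5-bis(methoxymethoxy)benzaldehyde
Conditions: NaH (2.4 equiv), THF/DMF, 0 °C → rt; then **2** (2.4 equiv)
Reagents that add atoms: MOMCl, COCCl
Why: Williamson-type O-alkylation of the phenoxides masks the B-ring phenols so the aldehyde can undergo base-mediated aldol condensation. MOM ethers are stable to base and to the organocatalyst. They are removed under mild acid, without hydrogenolysis, so the prenyl alkenes survive.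

**Step 2**
Reactants: **4** 2',4',6'-trihydroxyacetophenone; **5** prenyl bromide
Product: **6** 1-[2,4,6-trihydroxy-3,5-bis(3-methylbut-2-en-1-yl)phenyl]ethan-1-one
Conditions: **5** (2.2 equiv), KOH (3 equiv), MeOH/H2O, 0 °C → rt, 4 h; chromatographic separation from the mono-prenyl product
Reagents that add atoms: prenyl bromide, CC(C)=CCBr
Why: Phloroglucinol-type phenoxides in protic solvent undergo C-alkylation, because hydrogen bonding to oxygen favors attack through carbon. The only nucleophilic ring carbons (C3 and C5) are equivalent, so diprenylation gives one regioisomer. The yield is moderate, limited by mono-prenyl and over-alkylated by-products.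

**Step 3**
Reactants: **6** 3,5-diprenylphloroacetophenone; **3** 3,5-bis(methoxymethoxy)benzaldehyde
Product: **7** (E)-3-[3,5-bis(methoxymethoxy)phenyl]-1-[2,4,6-trihydroxy-3,5-bis(3-methylbut-2-en-1-yl)phenyl]prop-2-en-1-one
Conditions: KOH (6 equiv), EtOH/H2O, rt → 45 °C, 48 h; cool to 0 °C, quench to pH ≈ 5 with aq. citric acid; silica chromatography to remove any racemic flavanone
Reagents that add atoms: none
Why: This is a Claisen–Schmidt aldol condensation. Excess base covers the three acidic phenols, and the E-enone forms by E1cB dehydration. Mild quenching to pH ≈ 5 keeps the MOM acetals intact and limits uncontrolled cyclization of the chalcone.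

**Step 4**
Reactants: **7** chalcone; **8** (catalyst, 10 mol %): 9-epi-amino-quinine- or 9-epi-amino-quinidine-derived 3,5-bis(CF3)phenyl squaramide, as the single pseudoenantiomer that gives (2S)-**9**
Product: **9** (2S)-5,7-dihydroxy-2-[3,5-bis(methoxymethoxy)phenyl]-6,8-bis(3-methylbut-2-en-1-yl)chroman-4-one
Conditions: **8** (10 mol %), CH2Cl2/MTBE (1:1), –20 °C, 4–5 d; direct chromatography on silica
Reagents that add atoms: none (catalyst only)
Why: Proposed new method: a bifunctional quinuclidine/squaramide catalyst binds the 2'-phenol and the enone carbonyl in a chiral ion pair, and delivers the phenoxide to one enone face in an intramolecular oxa-Michael reaction, which sets C2. Low temperature and a mildly basic catalyst limit retro-Michael racemization. The closest known reactions are bifunctional-amine catalysed cyclization of simple 2'-hydroxychalcones and iminophosphorane-catalysed oxa-Michael reactions. The new element is the substrate: a fully hydroxylated, diprenylated, push–pull deactivated chalcone whose carbonyl is locked by two chelating OH groups, for which the catalyst must outcompete the racemic background reaction.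

**Step 5**
Reactants: **9** (2S)-bis-MOM flavanone
Product: **10** target, (2S)-5,7,3',5'-tetrahydroxy-6,8-diprenylflavanone
Conditions: Amberlyst-15, MeOH, 40 °C, 12 h (filter, concentrate)
Reagents that add atoms: none
Why: Acid-catalyzed acetal cleavage removes the aryl MOM ethers, and MeOH traps the MOM cation as CH2(OMe)2. The C2 stereocenter is not touched: the meta-dioxygenated B ring does not stabilize a benzylic cation, so ring opening and racemization are disfavored. The isolated prenyl groups survive the mild heterogeneous acid.

## Compound list
1 | 3,5-dihydroxybenzaldehyde | O=Cc1cc(O)cc(O)c1 | starting material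
2 | chloromethyl methyl ether | COCCl | starting material
3 | 3,5-bis(methoxymethoxy)benzaldehyde | O=Cc1cc(OCOC)cc(OCOC)c1 | intermediate
4 | 2',4',6'-trihydroxyacetophenone | CC(=O)c1c(O)cc(O)cc1O | starting material
5 | prenyl bromide | CC(C)=CCBr | starting material
6 | 3,5-diprenyl-2,4,6-trihydroxyacetophenone | CC(=O)c1c(O)c(CC=C(C)C)c(O)c(CC=C(C)C)c1O | intermediate
7 | (E)-chalcone, bis-MOM | O=C(/C=C/c1cc(OCOC)cc(OCOC)c1)c1c(O)c(CC=C(C)C)c(O)c(CC=C(C)C)c1O | intermediate
8 | 9-epi-amino-quinine- or 9-epi-amino-quinidine-derived squaramide organocatalyst, drawn without its configuration | COC1=CC2=C(C=CN=C2C=C1)C(C3CC4CCN3CC4C=C)NC5=C(NC6=CC(=CC(=C6)C(F)(F)F)C(F)(F)F)C(=O)C5=O | starting material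
9 | (2S)-flavanone, bis-MOM | CC(C)=CCc1c(O)c(CC=C(C)C)c2c(c1O)C(=O)C[C@@H](c1cc(OCOC)cc(OCOC)c1)O2 | intermediate
10 | target, (2S)-6,8-diprenyl-5,7,3',5'-tetrahydroxyflavanone | CC(C)=CCc1c(O)c(CC=C(C)C)c2c(c1O)C(=O)C[C@@H](c1cc(O)cc(O)c1)O2 | target

## Final tally
Total steps: 5. Longest linear sequence: 4 (steps 2 → 3 → 4 → 5).

**Three steps most likely to fail**
1. **Step 4 (the proposed new step):** the electron-rich, doubly chelated chalcone may be too unreactive, or the ee may erode through retro-Michael racemization. Both pseudoenantiomers of catalyst **8** may have to be tried to find which gives (2S)-**9**.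
   Fallback (known chemistry): cyclize **7** racemically (NaOAc, EtOH, reflux), then isolate the (S)-flavanone **9** by preparative chiral-stationary-phase HPLC (amylose-type column).
2. **Step 3:** the tri-anionic acetophenone may be a poor aldol donor, giving low conversion.
   Fallback: bis-MOM-protect the 4'- and 6'-OH groups of **6** (MOMCl, iPr2NEt; the chelated 2'-OH stays free), run the Claisen–Schmidt condensation on that ketone under standard KOH/EtOH conditions, and remove all MOM groups in the final step. This adds one step.
3. **Step 5:** acid may cyclize an ortho-prenyl phenol to a chroman or open the flavanone.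
   Fallback: replace the MOM groups with allyl ethers (use 3,5-bis(allyloxy)benzaldehyde in Step 3) and remove them near-neutrally with Pd(PPh3)4/morpholine.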